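**Retrosynthetic overview**
- Target 26 comes from diketone 25 by cleaving four methyl and two ethyl aryl ethers; 25 comes from benzannulation product 23 by desilylation and oxidation of the two benzylic carbinols.
- The strategy rests on the two terminal rings C and D. Each is a 2-acylresorcinol: the chain-bearing C2 lies between the O-bearing C1 and C3, and C4, C5, C6 are three adjacent unsubstituted CH.
- Rings C and D are made last and together, by benzannulation of bis(1-ethoxyalkyne) 15 with two molecules of cyclobutenone 18. Per ring this forms C1–C2, C3–C4 and C1–C6 (C1 = former ketene carbonyl carbon, C2/C3 = alkyne carbons, C4–C6 = cyclobutenone CH carbons).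
- 15 comes from dialdehyde 11 and two molecules of ethoxyacetylene 12; 11 comes from biaryl dialdehyde 5 by double Wittig with a C8 hydroxyalkyl ylide, hydrogenation and oxidation.
- Rings A and B are bought (1 and 4) and joined first by Suzuki coupling; 18 comes from acid 16. Ring order: A and B purchased, biaryl bond, chains, then rings C and D in one operation.

Key step: step 12

Assumption: the two carbinol carbons made in step 8 are carried as a diastereomer mixture because both become ketones in step 14; the target has no stereocentre, and its biaryl axis (one ortho substituent on each ring) is not configurationally stable.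

The route is two-directional from compound 5 onward. In steps 5, 8 and 12 the biaryl takes up two molecules of the numbered partner, one per arm; the second molecule is entered under "Reagents that add atoms".

**Step 1**
Reactants: 1 5-bromovanillin
Product: 2 3-bromo-4,5-dimethoxybenzaldehyde
Conditions: MeI, K2CO3, DMF, rt
Reagents that add atoms: iodomethane, CI
Why: Williamson O-methylation of the acidic phenol para to the formyl group; the aldehyde and aryl bromide are inert to K2CO3/MeI.

**Step 2**
Reactants: 2 3-bromo-4,5-dimethoxybenzaldehyde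
Product: 3 3,4-dimethoxy-5-(4,4,5,5-tetramethyl-1,3,2-dioxaborolan-2-yl)benzaldehyde
Conditions: B2pin2, PdCl2(dppf), KOAc, 1,4-dioxane, 90 °C
Reagents that add atoms: bis(pinacolato)diboron, CC1(C)OB(OC1(C)C)B1OC(C)(C)C(C)(C)O1
Why: Miyaura borylation (oxidative addition of zerovalent palladium to the aryl bromide, acetate-assisted transmetalation); boron is placed on this ring so that no ortho-formyl arylboronate, prone to protodeboronation, is needed.

**Step 3**
Reactants: 3 3,4-dimethoxy-5-(pinacolboryl)benzaldehyde and 4 6-bromoveratraldehyde (2-bromo-4,5-dimethoxybenzaldehyde)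
Product: 5 4,5,5',6'-tetramethoxybiphenyl-2,3'-dicarbaldehyde (ring A: 3-formyl-5,6-dimethoxyphenyl; ring B: 2-formyl-4,5-dimethoxyphenyl)
Conditions: Pd(PPh3)4, K2CO3, 1,4-dioxane/H2O, 90 °C
Reagents that add atoms: none
Why: Suzuki–Miyaura coupling forming a biaryl bond with only one ortho substituent on each partner; both aldehydes tolerate aqueous carbonate.

**Step 4**
Reactants: 6 8-bromooctan-1-ol
Product: 7 (8-hydroxyoctyl)triphenylphosphonium bromide
Conditions: PPh3, MeCN, reflux
Reagents that add atoms: triphenylphosphine, c1ccc(cc1)P(c1ccccc1)c1ccccc1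
Why: SN2 quaternisation of triphenylphosphine by the primary bromide; the free hydroxyl does not interfere.

**Step 5**
Reactants: 5 biaryl dialdehyde and 7 (8-hydroxyoctyl)triphenylphosphonium bromide (two equivalents consumed, one per formyl group; used in slight excess)
Product: 9 9,9'-(4,5,5',6'-tetramethoxybiphenyl-2,3'-diyl)bis(non-8-en-1-ol) (E/Z mixture), via alkoxide ylide 8 (not isolated)
Conditions: 7 (2.5 equiv), NaHMDS (two equiv per 7), THF, 0 °C; then 5, 0 °C to rt; then H2O
Reagents that add atoms: (8-hydroxyoctyl)triphenylphosphonium bromide (second equivalent), OCCCCCCCC[P+](c1ccccc1)(c1ccccc1)c1ccccc1.[Br-]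
Why: Double Wittig olefination with a non-stabilised ylide, one ylide per formyl group and the second equivalent of base covering each hydroxyl; alkene geometry is irrelevant because step 6 saturates both alkenes.

**Step 6**
Reactants: 9 bis(non-8-en-1-ol)
Product: 10 9,9'-(4,5,5',6'-tetramethoxybiphenyl-2,3'-diyl)di(nonan-1-ol)
Conditions: H2 (1 atm), Pd/C, EtOAc/EtOH, rt
Reagents that add atoms: none
Why: Heterogeneous catalytic hydrogenation of the two styrenyl alkenes; aryl methyl ethers and primary alcohols are untouched.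

**Step 7**
Reactants: 10 diol
Product: 11 9,9'-(4,5,5',6'-tetramethoxybiphenyl-2,3'-diyl)dinonanal
Conditions: Dess–Martin periodinane, CH2Cl2, rt
Reagents that add atoms: none
Why: Dess–Martin oxidation takes both primary alcohols to aldehydes without over-oxidation and leaves the electron-rich biaryl alone.

**Step 8**
Reactants: 11 dialdehyde and 12 ethoxyacetylene (two equivalents consumed, one per formyl group; used in slight excess)
Product: 14 11,11'-(4,5,5',6'-tetramethoxybiphenyl-2,3'-diyl)bis(1-ethoxyundec-1-yn-3-ol) (diastereomer mixture), via lithium ethoxyacetylide 13 (not isolated)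
Conditions: 12 (2.5 equiv), n-BuLi (2.4 equiv), THF, −78 °C; then 11, −78 to −40 °C; then H2O (basic work-up, Et3N-deactivated silica)
Reagents that add atoms: ethoxyacetylene (second equivalent), C#COCC
Why: 1,2-addition of a lithium acetylide to each of the two aliphatic aldehydes outruns enolisation at low temperature; the two new carbinol centres form unselectively, which is acceptable, and the acid-free work-up avoids Meyer–Schuster rearrangement of the ynol ether carbinol.

**Step 9**
Reactants: 14 bis(propargylic alcohol)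
Product: 15 11,11'-(4,5,5',6'-tetramethoxybiphenyl-2,3'-diyl)bis[3-(tert-butyldimethylsilyloxy)-1-ethoxyundec-1-yne] (diastereomer mixture)
Conditions: TBSCl (2.5 equiv), imidazole (5 equiv), DMF, 0 °C to rt
Reagents that add atoms: tert-butyldimethylsilyl chloride (two equivalents), CC(C)(C)[Si](C)(C)Cl
Why: Imidazole-mediated silylation of both secondary alcohols under buffered conditions; the silyl ether blocks Meyer–Schuster rearrangement and acylation of the carbinol by ketene in step 12.

**Step 10**
Reactants: 16 3-oxocyclobutanecarboxylic acid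
Product: 17 3-bromocyclobutanone
Conditions: HgO, Br2, MgSO4, CH2Cl2, reflux
Reagents that add atoms: bromine, BrBr
Why: Cristol–Firth variant of the Hunsdiecker reaction (radical bromodecarboxylation), a documented route to this bromoketone.

**Step 11**
Reactants: 17 3-bromocyclobutanone
Product: 18 cyclobut-2-enone
Conditions: n-Bu3N, neat, rt, reduced pressure, distilled into a −78 °C trap; kept as a cold toluene solution
Reagents that add atoms: none
Why: Amine-promoted dehydrobromination of a β-bromoketone (E1cB-type elimination); the volatile enone is removed from the base as it forms, which limits polymerisation.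

**Step 12**
Reactants: 15 bis(1-ethoxy-3-silyloxyalkyne) and 18 cyclobut-2-enone (two equivalents consumed, one per ynol ether; used in excess)
Product: 23 2,2'-[(4,5,5',6'-tetramethoxybiphenyl-2,3'-diyl)bis(1-(tert-butyldimethylsilyloxy)nonane-9,1-diyl)]bis(3-ethoxyphenol) (diastereomer mixture), via vinylketene 19 (not isolated), via bis(4-vinylcyclobutenone) 20 (not isolated), via bis(dienylketene) 21 (not isolated), via bis(cyclohexadienone) 22 (not isolated)
Conditions: 18 (excess, cold toluene solution added in portions), toluene, 80 °C, sealed vessel; then K2CO3, MeOH, rt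
Reagents that add atoms: cyclobut-2-enone (second equivalent), O=C1C=CC1
Why: Danheiser benzannulation, the known thermal union of cyclobutenones with 1-alkoxyalkynes to 3-alkoxyphenols, here run on both arms at once (one molecule of 18 per ynol ether) and with unsubstituted cyclobutenone, a less used partner: 4π electrocyclic opening of 18 gives vinylketene 19, whose C=C=O adds (2+2) to each ynol ether to give 4-vinylcyclobutenone 20 (bonds C1–C2 and C3–C4). A second, reversible 4π opening gives dienylketene 21, and each resorcinol ring is then closed by thermal disrotatory 6π electrocyclisation (bond C1–C6) to dienone 22, which tautomerises to the phenol. No stereocentre is created: the sp3 ring carbons of 20 and 22 are erased on aromatisation, and the two silyloxy carbons remain an uncontrolled mixture that step 14 removes. The selectivity needed is regiochemical and is secured by ynol ether polarisation: the alkyne carbon remote from OEt is the nucleophile and bonds to the electrophilic ketene carbonyl carbon, so the chain carbon C2 ends between C1–OH and C3–OEt. A bath at 80 °C stays below the retro-ene loss of ethylene from the ethoxyalkyne, portionwise excess of 18 offsets its polymerisation, and the K2CO3/MeOH treatment returns any phenol acylated by 19.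

**Step 13**
Reactants: 23 bis(silyloxyalkyl) bis(ethoxyphenol)
Product: 24 2,2'-[(4,5,5',6'-tetramethoxybiphenyl-2,3'-diyl)bis(1-hydroxynonane-9,1-diyl)]bis(3-ethoxyphenol) (diastereomer mixture)
Conditions: TBAF, AcOH, THF, rt; crude product used directly
Reagents that add atoms: none
Why: Fluoride-induced Si–O cleavage; the acetic acid buffer keeps the phenols protonated, so the sensitive o-hydroxybenzylic alcohol is not exposed to strong base or acid.

**Step 14**
Reactants: 24 bis(benzylic carbinol)
Product: 25 9,9'-(4,5,5',6'-tetramethoxybiphenyl-2,3'-diyl)bis[1-(2-ethoxy-6-hydroxyphenyl)nonan-1-one]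
Conditions: activated MnO2 (excess), CH2Cl2, rt
Reagents that add atoms: none
Why: MnO2 oxidation is selective for benzylic alcohols, and the o-hydroxyaryl ketone product is stabilised by an intramolecular hydrogen bond; this removes both carbinol stereocentres.

**Step 15**
Reactants: 25 bis(2-ethoxy-6-hydroxyphenyl ketone)
Product: 26 9,9'-(4,5,5',6'-tetrahydroxybiphenyl-2,3'-diyl)bis[1-(2,6-dihydroxyphenyl)nonan-1-one] (target)
Conditions: BBr3 (excess), CH2Cl2, −78 °C to rt; then H2O, degassed work-up
Reagents that add atoms: none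
Why: BBr3 dealkylation of aryl ethers cleaves the four methyl and two ethyl ethers (the ethoxy groups ortho to the ketone are chelation-assisted), and hydrolysis of the borates frees both catechols and both resorcinols with the aryl ketones intact.

**Compound list**
1 | 5-bromovanillin | COc1cc(C=O)cc(Br)c1O | starting material
2 | 3-bromo-4,5-dimethoxybenzaldehyde | COc1cc(C=O)cc(Br)c1OC | intermediate
3 | 3,4-dimethoxy-5-(4,4,5,5-tetramethyl-1,3,2-dioxaborolan-2-yl)benzaldehyde | COc1cc(C=O)cc(B2OC(C)(C)C(C)(C)O2)c1OC | intermediate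
4 | 6-bromoveratraldehyde | COc1cc(Br)c(C=O)cc1OC | starting material
5 | 4,5,5',6'-tetramethoxybiphenyl-2,3'-dicarbaldehyde | COc1cc(C=O)cc(-c2cc(OC)c(OC)cc2C=O)c1OC | intermediate
6 | 8-bromooctan-1-ol | OCCCCCCCCBr | starting material
7 | (8-hydroxyoctyl)triphenylphosphonium bromide | OCCCCCCCC[P+](c1ccccc1)(c1ccccc1)c1ccccc1.[Br-] | intermediate
8 | sodium 8-(triphenylphosphoranylidene)octan-1-olate (alkoxide ylide) | [Na+].[O-]CCCCCCCC=P(c1ccccc1)(c1ccccc1)c1ccccc1 | intermediate
9 | 9,9'-(4,5,5',6'-tetramethoxybiphenyl-2,3'-diyl)bis(non-8-en-1-ol), E/Z mixture | OCCCCCCCC=Cc1cc(OC)c(OC)c(-c2cc(OC)c(OC)cc2C=CCCCCCCCO)c1 | intermediate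
10 | 9,9'-(4,5,5',6'-tetramethoxybiphenyl-2,3'-diyl)di(nonan-1-ol) | OCCCCCCCCCc1cc(OC)c(OC)c(-c2cc(OC)c(OC)cc2CCCCCCCCCO)c1 | intermediate
11 | 9,9'-(4,5,5',6'-tetramethoxybiphenyl-2,3'-diyl)dinonanal | O=CCCCCCCCCc1cc(OC)c(OC)c(-c2cc(OC)c(OC)cc2CCCCCCCCC=O)c1 | intermediate
12 | ethoxyacetylene | C#COCC | starting material
13 | lithium ethoxyacetylide | [Li]C#COCC | intermediate
14 | 11,11'-(4,5,5',6'-tetramethoxybiphenyl-2,3'-diyl)bis(1-ethoxyundec-1-yn-3-ol), diastereomer mixture | CCOC#CC(O)CCCCCCCCc1cc(OC)c(OC)c(-c2cc(OC)c(OC)cc2CCCCCCCCC(O)C#COCC)c1 | intermediate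
15 | 11,11'-(4,5,5',6'-tetramethoxybiphenyl-2,3'-diyl)bis[3-(tert-butyldimethylsilyloxy)-1-ethoxyundec-1-yne], diastereomer mixture | CCOC#CC(O[Si](C)(C)C(C)(C)C)CCCCCCCCc1cc(OC)c(OC)c(-c2cc(OC)c(OC)cc2CCCCCCCCC(C#COCC)O[Si](C)(C)C(C)(C)C)c1 | intermediate
16 | 3-oxocyclobutanecarboxylic acid | O=C1CC(C(=O)O)C1 | starting material
17 | 3-bromocyclobutanone | O=C1CC(Br)C1 | intermediate
18 | cyclobut-2-enone | O=C1C=CC1 | intermediate
19 | vinylketene (buta-1,3-dien-1-one) | C=CC=C=O | intermediate
20 | bis(4-vinylcyclobutenone): each arm of 15 converted to a 3-ethoxy-4-ethenylcyclobut-2-en-1-on-2-yl group on the silyloxy carbon | CCOC1=C(C(O[Si](C)(C)C(C)(C)C)CCCCCCCCc2cc(OC)c(OC)c(-c3cc(OC)c(OC)cc3CCCCCCCCC(O[Si](C)(C)C(C)(C)C)C3=C(OCC)C(C=C)C3=O)c2)C(=O)C1C=C | intermediate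
21 | bis(dienylketene): each arm a 3-ethoxy-1-oxohexa-1,3,5-trien-2-yl group with the ketene carbon and the vinyl group cis on C3=C4 | C=C/C=C(OCC)\C(=C=O)C(O[Si](C)(C)C(C)(C)C)CCCCCCCCc1cc(OC)c(OC)c(-c2cc(OC)c(OC)cc2CCCCCCCCC(O[Si](C)(C)C(C)(C)C)C(=C=O)/C(OCC)=C\C=C)c1 | intermediate
22 | bis(cyclohexa-2,4-dienone): each arm a 3-ethoxy-1-oxocyclohexa-2,4-dien-2-yl group | CCOC1=C(C(O[Si](C)(C)C(C)(C)C)CCCCCCCCc2cc(OC)c(OC)c(-c3cc(OC)c(OC)cc3CCCCCCCCC(O[Si](C)(C)C(C)(C)C)C3=C(OCC)C=CCC3=O)c2)C(=O)CC=C1 | intermediate
23 | 2,2'-[(4,5,5',6'-tetramethoxybiphenyl-2,3'-diyl)bis(1-(tert-butyldimethylsilyloxy)nonane-9,1-diyl)]bis(3-ethoxyphenol), diastereomer mixture | CCOc1cccc(O)c1C(O[Si](C)(C)C(C)(C)C)CCCCCCCCc1cc(OC)c(OC)c(-c2cc(OC)c(OC)cc2CCCCCCCCC(O[Si](C)(C)C(C)(C)C)c2c(O)cccc2OCC)c1 | intermediate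
24 | 2,2'-[(4,5,5',6'-tetramethoxybiphenyl-2,3'-diyl)bis(1-hydroxynonane-9,1-diyl)]bis(3-ethoxyphenol), diastereomer mixture | CCOc1cccc(O)c1C(O)CCCCCCCCc1cc(OC)c(OC)c(-c2cc(OC)c(OC)cc2CCCCCCCCC(O)c2c(O)cccc2OCC)c1 | intermediate
25 | 9,9'-(4,5,5',6'-tetramethoxybiphenyl-2,3'-diyl)bis[1-(2-ethoxy-6-hydroxyphenyl)nonan-1-one] | CCOc1cccc(O)c1C(=O)CCCCCCCCc1cc(OC)c(OC)c(-c2cc(OC)c(OC)cc2CCCCCCCCC(=O)c2c(O)cccc2OCC)c1 | intermediate
26 | 9,9'-(4,5,5',6'-tetrahydroxybiphenyl-2,3'-diyl)bis[1-(2,6-dihydroxyphenyl)nonan-1-one] | O=C(CCCCCCCCc1cc(O)c(O)c(-c2cc(O)c(O)cc2CCCCCCCCC(=O)c2c(O)cccc2O)c1)c1c(O)cccc1O | target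

**Step count**
Total: 15 steps. Longest linear sequence: 12 steps (1, 2, 3, 5, 6, 7, 8, 9, 12, 13, 14, 15).

**Steps most likely to fail**

Step 12 (double benzannulation). Cyclobutenone may polymerise, or react as a strained enone with the nucleophilic ynol ether, faster than it opens to 19. Capture of 19 by the hindered, inductively deactivated internal ynol ether may be slow, so that only one arm reacts. The o-(silyloxyalkyl)phenol may lose silanol thermally. The fallback sets out from dialdehyde 11 and brings in rings C and D preformed. 1,3-Dimethoxybenzene is lithiated between its two methoxy groups (n-BuLi, THF, 0 °C) to give 2,6-dimethoxyphenyllithium F1. Addition of two equivalents of F1 to the two aldehydes of 11 at −78 °C gives the bis(2,6-dimethoxyphenyl carbinol) F2. Dess–Martin oxidation gives the bis(2,6-dimethoxyphenyl ketone) F3. BBr3 then cleaves all eight methyl ethers, and the fallback comes back to the route at target 26.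

Step 14 (MnO2 oxidation with free phenols). One-electron oxidation of the electron-rich phenols (phenoxyl coupling), dehydration of the o-hydroxybenzylic alcohol to a quinone methide, and slow oxidation at the carbinol flanked by two ortho substituents may all compete. The fallback sets out from 23 and masks the phenols before the oxidation. O-Methylation (MeI, K2CO3, acetone) gives the bis(2-ethoxy-6-methoxyphenyl) silyl ether F4. TBAF gives the bis(2-ethoxy-6-methoxyphenyl carbinol) F5. Dess–Martin oxidation gives the bis(2-ethoxy-6-methoxyphenyl ketone) F6. BBr3 cleaves the six methyl and two ethyl ethers, and the fallback comes back at target 26.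

Step 11 (cyclobutenone preparation). The volatile enone may be lost to polymerisation or to conjugate addition of amine or bromide during elimination and cold-trap transfer, so that too little 18 of usable purity reaches step 12. The fallback sets out from 15 and makes vinylketene 19 without cyclobutenone. (E)-But-2-enoyl chloride (at least two equivalents) is added slowly to Et3N and 15 in CH2Cl2 at rt; 1,4-dehydrochlorination gives 19 in the flask, the same acid chloride/amine ketene generation used to make 3-ethoxycyclobutenones from ethoxyalkynes. Cycloaddition to both ynol ethers gives 20, where the fallback comes back to the route; heating 20 in toluene at 80 °C completes the sequence to 23. This fallback makes no compound outside the compound list.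

**Further compounds**
F1 | step 12 | 2,6-dimethoxyphenyllithium | [Li]c1c(OC)cccc1OC
F2 | step 12 | 9,9'-(4,5,5',6'-tetramethoxybiphenyl-2,3'-diyl)bis[1-(2,6-dimethoxyphenyl)nonan-1-ol], diastereomer mixture | COc1cccc(OC)c1C(O)CCCCCCCCc1cc(OC)c(OC)c(-c2cc(OC)c(OC)cc2CCCCCCCCC(O)c2c(OC)cccc2OC)c1
F3 | step 12 | 9,9'-(4,5,5',6'-tetramethoxybiphenyl-2,3'-diyl)bis[1-(2,6-dimethoxyphenyl)nonan-1-one] | COc1cccc(OC)c1C(=O)CCCCCCCCc1cc(OC)c(OC)c(-c2cc(OC)c(OC)cc2CCCCCCCCC(=O)c2c(OC)cccc2OC)c1
F4 | step 14 | 2,3'-bis[9-(tert-butyldimethylsilyloxy)-9-(2-ethoxy-6-methoxyphenyl)nonyl]-4,5,5',6'-tetramethoxybiphenyl, diastereomer mixture | CCOc1cccc(OC)c1C(O[Si](C)(C)C(C)(C)C)CCCCCCCCc1cc(OC)c(OC)c(-c2cc(OC)c(OC)cc2CCCCCCCCC(O[Si](C)(C)C(C)(C)C)c2c(OC)cccc2OCC)c1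
F5 | step 14 | 9,9'-(4,5,5',6'-tetramethoxybiphenyl-2,3'-diyl)bis[1-(2-ethoxy-6-methoxyphenyl)nonan-1-ol], diastereomer mixture | CCOc1cccc(OC)c1C(O)CCCCCCCCc1cc(OC)c(OC)c(-c2cc(OC)c(OC)cc2CCCCCCCCC(O)c2c(OC)cccc2OCC)c1
F6 | step 14 | 9,9'-(4,5,5',6'-tetramethoxybiphenyl-2,3'-diyl)bis[1-(2-ethoxy-6-methoxyphenyl)nonan-1-one] | CCOc1cccc(OC)c1C(=O)CCCCCCCCc1cc(OC)c(OC)c(-c2cc(OC)c(OC)cc2CCCCCCCCC(=O)c2c(OC)cccc2OCC)c1
F0 | step 11 | none | none
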